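**Plan**

1. Retrosynthesis: cut the C7–O decanoate ester, then C8–C8a (alkenyl–aldehyde coupling that opens ring B), then C4a=C5 (acetylide addition to a γ-pyranone followed by a Meyer–Schuster shift). This leaves 2-heptyl-5-iodo-4H-pyran-4-one and a C5–C8 alkyne carrying the C7 carbinol.
2. Enabling feature: the C8 carbonyl is bonded to C8a, the β-carbon of the ring A enol ether O2–C1=C8a. That carbon can carry iodine, so an alkenyl metal at C8a can add to a C8 aldehyde held by the tether C4a=C5–C6(=O)–C7 and close carbocyclic ring B.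
3. Forward order: ring A first (octanal + Danishefsky's diene, iodination at the dihydropyranone stage, dehydrogenation), then the chain is attached at C4a, then ring B is closed at C8–C8a, then C8 oxidation, desilylation and acylation.
4. Stereochemistry: the only stereocentre of the target, C7 (R), comes from Sharpless epoxidation of methallyl alcohol with L-(+)-DIPT. It is quaternary, so it cannot epimerise. The C8 carbinol centre formed on ring closure is erased by oxidation.

Key step: step 13

**Remarks and assumptions**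

- Atoms are numbered as in the isochromene core of the target (C1, O2, C3 bearing heptyl, C4, C4a, C5, C6, C7, C8, C8a), also in acyclic precursors.
- L-(+)-tartrate is taken to give the (S)-epoxide of methallyl alcohol, following the usual facial rule of the Sharpless epoxidation.
- The push–pull C4a=C5 bond of the pyranylidene ketones is assumed to equilibrate between E and Z at room temperature. SMILES show the Z form (C6 cis to C8a).
- Changes of the C7 descriptor along the route reflect CIP priorities only; no bond to C7 is broken after step 1.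
- TBS = tert-butyldimethylsilyl, PMB = 4-methoxybenzyl.

**Route**

Step 1
Reactants: 1 methallyl alcohol (2-methylprop-2-en-1-ol)
Product: 2 (S)-2-methylglycidol
Conditions: Ti(OiPr)4 (5 mol %), L-(+)-DIPT (6 mol %), t-BuOOH, 4 Å MS, CH2Cl2, −20 °C
Reagents that add atoms: tert-butyl hydroperoxide, CC(C)(C)OO
Why: Katsuki–Sharpless asymmetric epoxidation of a 2-substituted allylic alcohol, in which the titanium–L-(+)-tartrate complex should deliver oxygen to one enantioface and set the future C7 centre as the (S)-epoxide.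

Step 2
Reactants: 2 (S)-2-methylglycidol
Product: 3 (2S)-3-[(4-methoxybenzyl)oxy]-2-methylpropane-1,2-diol
Conditions: 4-MeOC6H4CH2OH (3 equiv), NaH (0.2 equiv), DMF, 60 °C
Reagents that add atoms: 4-methoxybenzyl alcohol, COc1ccc(CO)cc1
Why: Base-mediated SN2 opening of the epoxide at its unsubstituted carbon by the PMB alkoxide (the degenerate Payne isomer leads to the same diol), so no bond to the quaternary centre is broken and the two CH2O arms become distinguishable.

Step 3
Reactants: 3 (2S)-3-[(4-methoxybenzyl)oxy]-2-methylpropane-1,2-diol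
Product: 4 (2R)-1,2-bis(tert-butyldimethylsilyloxy)-3-[(4-methoxybenzyl)oxy]-2-methylpropane
Conditions: TBSOTf (2.5 equiv), 2,6-lutidine, CH2Cl2, 0 °C → rt
Reagents that add atoms: tert-butyldimethylsilyl triflate, CC(C)(C)[Si](C)(C)OS(=O)(=O)C(F)(F)F
Why: Silyl triflate with a hindered pyridine base is the standard silylation that also protects a tertiary hydroxyl, giving the primary (future C8) and tertiary (C7) silyl ethers in one operation.

Step 4
Reactants: 4 (2R)-1,2-bis(tert-butyldimethylsilyloxy)-3-[(4-methoxybenzyl)oxy]-2-methylpropane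
Product: 5 (2R)-2,3-bis(tert-butyldimethylsilyloxy)-2-methylpropan-1-ol
Conditions: DDQ, CH2Cl2–pH 7 buffer, 0 °C → rt
Reagents that add atoms: none
Why: Oxidative PMB ether cleavage by DDQ (benzylic hydride abstraction, then hydrolysis of the oxocarbenium ion) is selective over silyl ethers under buffered conditions.

Step 5
Reactants: 5 (2R)-2,3-bis(tert-butyldimethylsilyloxy)-2-methylpropan-1-ol
Product: 6 (2S)-2,3-bis(tert-butyldimethylsilyloxy)-2-methylpropanal
Conditions: Dess–Martin periodinane, NaHCO3, CH2Cl2, 0 °C → rt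
Reagents that add atoms: none
Why: Dess–Martin oxidation of a primary alcohol gives an aldehyde without an α-hydrogen, so the adjacent C7 centre cannot epimerise.

Step 6
Reactants: 6 (2S)-2,3-bis(tert-butyldimethylsilyloxy)-2-methylpropanal
Product: 7 (3R)-3,4-bis(tert-butyldimethylsilyloxy)-3-methylbut-1-yne
Conditions: dimethyl (1-diazo-2-oxopropyl)phosphonate, K2CO3, MeOH, 0 °C → rt
Reagents that add atoms: dimethyl (1-diazo-2-oxopropyl)phosphonate (Ohira–Bestmann reagent), CC(=O)C(=[N+]=[N-])P(=O)(OC)OC
Why: Seyferth–Gilbert homologation in its Ohira–Bestmann form converts the non-enolisable aldehyde into the terminal alkyne under mild carbonate conditions and brings in the carbon that becomes C5.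

Step 7
Reactants: 8 octanal; 9 Danishefsky's diene ((E)-1-methoxy-3-(trimethylsilyloxy)buta-1,3-diene)
Product: 11 2-heptyl-2,3-dihydro-4H-pyran-4-one (racemic), via cycloadduct 10 (not isolated)
Conditions: ZnCl2 (10 mol %), THF, rt; then TFA (cat.), wet CH2Cl2, 0 °C
Reagents that add atoms: none
Why: Lewis acid-catalysed hetero-Diels–Alder reaction of the siloxy diene with an aliphatic aldehyde, then acid-induced loss of methanol and the silyl group, gives the dihydropyranone, whose racemic C2 centre disappears in step 9.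

Step 8
Reactants: 11 2-heptyl-2,3-dihydro-4H-pyran-4-one
Product: 12 2-heptyl-5-iodo-2,3-dihydro-4H-pyran-4-one (racemic)
Conditions: I2, pyridine–CH2Cl2, 0 °C → rt
Reagents that add atoms: iodine, II
Why: Johnson α-iodination of an enone (pyridine addition, iodination of the enolate, elimination) can only occur at the single enone α-carbon C5 of the dihydropyranone, which places iodine regiospecifically on the future C8a, a choice that the aromatised pyranone with its two similar positions would not guarantee.

Step 9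
Reactants: 12 2-heptyl-5-iodo-2,3-dihydro-4H-pyran-4-one
Product: 14 2-heptyl-5-iodo-4H-pyran-4-one, via silyl dienol ether 13 (not isolated)
Conditions: LiN(SiMe3)2, Me3SiCl, THF, −78 °C; then DDQ, CH2Cl2, 0 °C → rt
Reagents that add atoms: none
Why: Kinetic enolisation at C3 with in situ O-silylation gives a 2H-pyran dienol ether from which DDQ abstracts the allylic, oxygen-activated C2 hydride, and the resulting 4-silyloxypyrylium ion loses silicon to give the γ-pyranone (dehydrogenation of a silyl enol ether).

Step 10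
Reactants: 7 (3R)-3,4-bis(tert-butyldimethylsilyloxy)-3-methylbut-1-yne; 14 2-heptyl-5-iodo-4H-pyran-4-one
Product: 17 (3S)-3,4-bis(tert-butyldimethylsilyloxy)-1-(2-heptyl-5-iodo-4H-pyran-4-ylidene)-3-methylbutan-2-one, via lithium acetylide 15 (not isolated), via propargylic pyranol 16 (not isolated)
Conditions: n-BuLi, THF, −78 °C; 14, −78 → −20 °C; H2O; then PPTS (cat.), THF–H2O, rt → 40 °C
Reagents that add atoms: water, O (supplies the C6 carbonyl oxygen; the C4a hydroxyl leaves as water)
Why: 1,2-Addition of the lithium acetylide to the pyranone carbonyl is followed by a Meyer–Schuster rearrangement in which the bis-vinylic tertiary propargylic alcohol ionises to a 4-alkynylpyrylium ion, water adds at the distal alkyne carbon C6 and the allenol tautomerises to the pyranylidene ketone, a vinylogous ester that is the thermodynamic sink.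

Step 11
Reactants: 17 (3S)-3,4-bis(tert-butyldimethylsilyloxy)-1-(2-heptyl-5-iodo-4H-pyran-4-ylidene)-3-methylbutan-2-one
Product: 18 (3S)-3-(tert-butyldimethylsilyloxy)-1-(2-heptyl-5-iodo-4H-pyran-4-ylidene)-4-hydroxy-3-methylbutan-2-one
Conditions: HF·pyridine, pyridine, THF, 0 °C
Reagents that add atoms: none
Why: Buffered HF·pyridine cleaves the unhindered primary TBS ether much faster than the tertiary one, a standard steric differentiation of silyl ethers, under non-basic conditions that avoid silyl migration and retro-aldol loss of C8.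

Step 12
Reactants: 18 (3S)-3-(tert-butyldimethylsilyloxy)-1-(2-heptyl-5-iodo-4H-pyran-4-ylidene)-4-hydroxy-3-methylbutan-2-one
Product: 19 (2S)-2-(tert-butyldimethylsilyloxy)-4-(2-heptyl-5-iodo-4H-pyran-4-ylidene)-2-methyl-3-oxobutanal
Conditions: Dess–Martin periodinane, NaHCO3, CH2Cl2, 0 °C
Reagents that add atoms: none
Why: Dess–Martin oxidation under buffered, non-nucleophilic conditions should give the β-keto aldehyde, which has no α-hydrogen and is used at once because such aldehydes lose the formyl group to nucleophiles.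

Step 13
Reactants: 19 (2S)-2-(tert-butyldimethylsilyloxy)-4-(2-heptyl-5-iodo-4H-pyran-4-ylidene)-2-methyl-3-oxobutanal
Product: 20 (7S)-7-(tert-butyldimethylsilyloxy)-3-heptyl-8-hydroxy-7-methyl-7,8-dihydro-6H-isochromen-6-one (both C8 epimers)
Conditions: CrCl2 (6 equiv), NiCl2 (5 mol %), degassed DMF, rt, 0.005 M
Reagents that add atoms: none
Why: Zerovalent nickel, generated from NiCl2 by the excess CrCl2 (divalent chromium), undergoes oxidative addition at the C8a–I bond and passes the alkenyl group to chromium, and the alkenyl reagent of trivalent chromium then attacks the C8 aldehyde, the known intramolecular Nozaki–Hiyama–Kishi coupling of an alkenyl iodide with an aldehyde. Ring B closes in a 6-exo-trig mode through C8a–C4a–C5–C6–C7–C8, the aldehyde oxygen staying outside the ring. The iodine installed in step 8 decides that C8a and not the similarly activated C4 is joined to C8, and the organochromium reagent should select the aldehyde over the deactivated vinylogous-ester ketone at C6, whose attack would require a four-membered ring. Only the Z isomer about C4a=C5 can cyclise, and the low rotation barrier of this push–pull bond, lowered further by chromium salts bound to the C6 oxygen, should supply it from the E isomer. The new C8 carbinol centre is not controlled and is removed in step 14, while C7 is untouched because the aldehyde next to it cannot enolise.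

Step 14
Reactants: 20 (7S)-7-(tert-butyldimethylsilyloxy)-3-heptyl-8-hydroxy-7-methyl-7,8-dihydro-6H-isochromen-6-one
Product: 21 (7R)-7-(tert-butyldimethylsilyloxy)-3-heptyl-7-methyl-6H-isochromene-6,8(7H)-dione
Conditions: Dess–Martin periodinane, NaHCO3, CH2Cl2, rt
Reagents that add atoms: none
Why: Dess–Martin oxidation of the allylic C8 carbinol gives the non-enolisable 6,8-dione, so both C8 epimers converge on one compound.

Step 15
Reactants: 21 (7R)-7-(tert-butyldimethylsilyloxy)-3-heptyl-7-methyl-6H-isochromene-6,8(7H)-dione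
Product: 22 (7R)-3-heptyl-7-hydroxy-7-methyl-6H-isochromene-6,8(7H)-dione
Conditions: HF·pyridine, THF, 0 °C → rt
Reagents that add atoms: none
Why: Fluoride-driven Si–O cleavage under acidic HF·pyridine conditions should free the tertiary C7 hydroxyl without exposing the base-sensitive α-hydroxy-β-diketone and pyran ring to alkoxide or amine nucleophiles.

Step 16
Reactants: 22 (7R)-3-heptyl-7-hydroxy-7-methyl-6H-isochromene-6,8(7H)-dione; 23 decanoyl chloride
Product: 24 (7R)-3-heptyl-7-methyl-6,8-dioxo-7,8-dihydro-6H-isochromen-7-yl decanoate (target, CNP0197863.1)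
Conditions: Et3N, DMAP (cat.), CH2Cl2, 0 °C → rt
Reagents that add atoms: none
Why: DMAP-catalysed acylation of the tertiary alcohol by the acid chloride through an acylpyridinium ion is a standard esterification for hindered hydroxyls, and the quaternary C7 cannot epimerise.

**Compound list**

1 | methallyl alcohol (2-methylprop-2-en-1-ol) | C=C(C)CO | starting material
2 | (S)-2-methylglycidol | C[C@]1(CO)CO1 | intermediate
3 | (2S)-3-[(4-methoxybenzyl)oxy]-2-methylpropane-1,2-diol | C[C@](O)(CO)COCc1ccc(OC)cc1 | intermediate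
4 | (2R)-1,2-bis(tert-butyldimethylsilyloxy)-3-[(4-methoxybenzyl)oxy]-2-methylpropane | C[C@](O[Si](C)(C)C(C)(C)C)(CO[Si](C)(C)C(C)(C)C)COCc1ccc(OC)cc1 | intermediate
5 | (2R)-2,3-bis(tert-butyldimethylsilyloxy)-2-methylpropan-1-ol | C[C@](O[Si](C)(C)C(C)(C)C)(CO[Si](C)(C)C(C)(C)C)CO | intermediate
6 | (2S)-2,3-bis(tert-butyldimethylsilyloxy)-2-methylpropanal | C[C@](O[Si](C)(C)C(C)(C)C)(CO[Si](C)(C)C(C)(C)C)C=O | intermediate
7 | (3R)-3,4-bis(tert-butyldimethylsilyloxy)-3-methylbut-1-yne | C[C@](O[Si](C)(C)C(C)(C)C)(CO[Si](C)(C)C(C)(C)C)C#C | intermediate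
8 | octanal | CCCCCCCC=O | starting material
9 | Danishefsky's diene, (E)-1-methoxy-3-(trimethylsilyloxy)buta-1,3-diene | CO/C=C/C(=C)O[Si](C)(C)C | starting material
10 | 2-heptyl-6-methoxy-4-(trimethylsilyloxy)-3,6-dihydro-2H-pyran (racemic, cis/trans mixture) | CCCCCCCC1CC(O[Si](C)(C)C)=CC(OC)O1 | intermediate (not isolated)
11 | 2-heptyl-2,3-dihydro-4H-pyran-4-one (racemic) | CCCCCCCC1CC(=O)C=CO1 | intermediate
12 | 2-heptyl-5-iodo-2,3-dihydro-4H-pyran-4-one (racemic) | CCCCCCCC1CC(=O)C(I)=CO1 | intermediate
13 | 2-heptyl-5-iodo-4-(trimethylsilyloxy)-2H-pyran (racemic) | CCCCCCCC1C=C(O[Si](C)(C)C)C(I)=CO1 | intermediate (not isolated)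
14 | 2-heptyl-5-iodo-4H-pyran-4-one | CCCCCCCC1=CC(=O)C(I)=CO1 | intermediate
15 | lithium (3R)-3,4-bis(tert-butyldimethylsilyloxy)-3-methylbut-1-yn-1-ide | C[C@](O[Si](C)(C)C(C)(C)C)(CO[Si](C)(C)C(C)(C)C)C#C[Li] | intermediate (not isolated)
16 | 4-[(3R)-3,4-bis(tert-butyldimethylsilyloxy)-3-methylbut-1-yn-1-yl]-2-heptyl-5-iodo-4H-pyran-4-ol (both epimers at the pyran carbinol carbon) | C[C@](O[Si](C)(C)C(C)(C)C)(CO[Si](C)(C)C(C)(C)C)C#CC1(O)C=C(CCCCCCC)OC=C1I | intermediate (not isolated)
17 | (3S)-3,4-bis(tert-butyldimethylsilyloxy)-1-(2-heptyl-5-iodo-4H-pyran-4-ylidene)-3-methylbutan-2-one (Z form shown) | C[C@](O[Si](C)(C)C(C)(C)C)(CO[Si](C)(C)C(C)(C)C)C(=O)/C=C1/C=C(CCCCCCC)OC=C1I | intermediate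
18 | (3S)-3-(tert-butyldimethylsilyloxy)-1-(2-heptyl-5-iodo-4H-pyran-4-ylidene)-4-hydroxy-3-methylbutan-2-one (Z form shown) | C[C@](O[Si](C)(C)C(C)(C)C)(CO)C(=O)/C=C1/C=C(CCCCCCC)OC=C1I | intermediate
19 | (2S)-2-(tert-butyldimethylsilyloxy)-4-(2-heptyl-5-iodo-4H-pyran-4-ylidene)-2-methyl-3-oxobutanal (Z form shown) | CC(C)(C)[Si](C)(C)O[C@@](C)(C=O)C(=O)/C=C1/C=C(CCCCCCC)OC=C1I | intermediate
20 | (7S)-7-(tert-butyldimethylsilyloxy)-3-heptyl-8-hydroxy-7-methyl-7,8-dihydro-6H-isochromen-6-one (C8 epimers) | CC(C)(C)[Si](C)(C)O[C@]1(C)C(=O)C=C2C=C(CCCCCCC)OC=C2C1O | intermediate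
21 | (7R)-7-(tert-butyldimethylsilyloxy)-3-heptyl-7-methyl-6H-isochromene-6,8(7H)-dione | CC(C)(C)[Si](C)(C)O[C@]1(C)C(=O)C=C2C=C(CCCCCCC)OC=C2C1=O | intermediate
22 | (7R)-3-heptyl-7-hydroxy-7-methyl-6H-isochromene-6,8(7H)-dione | O[C@]1(C)C(=O)C=C2C=C(CCCCCCC)OC=C2C1=O | intermediate
23 | decanoyl chloride | CCCCCCCCCC(Cl)=O | starting material
24 | (7R)-3-heptyl-7-methyl-6,8-dioxo-7,8-dihydro-6H-isochromen-7-yl decanoate | CCCCCCCCCC(=O)O[C@]1(C)C(=O)C=C2C=C(CCCCCCC)OC=C2C1=O | target

**Step count**

Total: 16 steps. Longest linear sequence: 13 steps (steps 1–6 and 10–16); the pyranone branch (steps 7–9) has 3 steps.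

**Steps most likely to fail, with fallbacks**

Step 10. The acetylide may deprotonate the heptyl α-CH2 of the pyranone (vinylogous enolisation) or add in conjugate fashion at C1 instead of at the carbonyl. After ionisation, water may attack the pyrylium ring at C1 and open it, or the hydration of the alkynylpyrylium ion may stall. The fallback makes the C4a=C5 bond by C-acylation of a methylenepyran; it sets out from 14 and 6 and comes back at 17.
- From 14, MeMgBr (THF, −78 °C) should add to the carbonyl to give 2-heptyl-5-iodo-4-methyl-4H-pyran-4-ol F1, which HBF4·OEt2 dehydrates to 2-heptyl-5-iodo-4-methylpyrylium tetrafluoroborate F2.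
- From 6, oxidation with NaClO2, NaH2PO4 and 2-methylbut-2-ene should give (2S)-2,3-bis(tert-butyldimethylsilyloxy)-2-methylpropanoic acid F3, which 1-chloro-N,N,2-trimethylprop-1-enylamine converts under neutral conditions into (2S)-2,3-bis(tert-butyldimethylsilyloxy)-2-methylpropanoyl chloride F4.
- 2,6-Di-tert-butylpyridine in CH2Cl2 should release from F2 the anhydrobase 2-heptyl-5-iodo-4-methylene-4H-pyran F5 in the flask; its exocyclic carbon is acylated by F4, and loss of HCl gives 17. Alkyne 7 is then not needed.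

Step 13. Nickel insertion into the electron-rich β-alkoxyvinyl iodide may be slow. The alkenylchromium species may be protonated before it cyclises if rotation about C4a=C5 is slow, so that iodine is lost without ring closure. The β-keto aldehyde may also lose its formyl group during the long reaction. The fallback closes the same bond by rhodium-catalysed addition of an alkenylboronate to the aldehyde; it sets out from 17 and comes back at 20.
- Miyaura borylation of 17 (B2pin2, Pd(dppf)Cl2, KOAc, dioxane, 80 °C) should replace iodine and give (3S)-3,4-bis(tert-butyldimethylsilyloxy)-1-[2-heptyl-5-(4,4,5,5-tetramethyl-1,3,2-dioxaborolan-2-yl)-4H-pyran-4-ylidene]-3-methylbutan-2-one F6.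
- HF·pyridine/pyridine frees the primary alcohol (3S)-3-(tert-butyldimethylsilyloxy)-1-[2-heptyl-5-(4,4,5,5-tetramethyl-1,3,2-dioxaborolan-2-yl)-4H-pyran-4-ylidene]-4-hydroxy-3-methylbutan-2-one F7.
- Dess–Martin oxidation gives the boronate aldehyde (2S)-2-(tert-butyldimethylsilyloxy)-4-[2-heptyl-5-(4,4,5,5-tetramethyl-1,3,2-dioxaborolan-2-yl)-4H-pyran-4-ylidene]-2-methyl-3-oxobutanal F8.
- [Rh(cod)OH]2 (cat.) in dioxane–H2O should bring about transmetalation from boron to rhodium and intramolecular 1,2-addition to the aldehyde, giving 20.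

Step 9. DDQ may add to the silyl dienol ether or oxidise the iodine-bearing enol ether instead of abstracting the C2 hydride, and premature loss of the silyl group would return 12. The fallback replaces hydride abstraction by selenoxide elimination; it sets out from 12 and comes back at 14.
- α-Selenation of 12 (LiN(SiMe3)2, PhSeCl, THF, −78 °C) should give 2-heptyl-5-iodo-3-(phenylselanyl)-2,3-dihydro-4H-pyran-4-one F9.
- Oxidation with H2O2/pyridine in CH2Cl2 at 0 °C forms the selenoxide, which undergoes syn-elimination toward C2 and gives 14.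

**Further compounds**

F1 | step 10 | 2-heptyl-5-iodo-4-methyl-4H-pyran-4-ol (racemic) | CCCCCCCC1=CC(C)(O)C(I)=CO1
F2 | step 10 | 2-heptyl-5-iodo-4-methylpyrylium tetrafluoroborate | CCCCCCCc1cc(C)c(I)c[o+]1.F[B-](F)(F)F
F3 | step 10 | (2S)-2,3-bis(tert-butyldimethylsilyloxy)-2-methylpropanoic acid | C[C@](O[Si](C)(C)C(C)(C)C)(CO[Si](C)(C)C(C)(C)C)C(=O)O
F4 | step 10 | (2S)-2,3-bis(tert-butyldimethylsilyloxy)-2-methylpropanoyl chloride | C[C@](O[Si](C)(C)C(C)(C)C)(CO[Si](C)(C)C(C)(C)C)C(=O)Cl
F5 | step 10 | 2-heptyl-5-iodo-4-methylene-4H-pyran | CCCCCCCC1=CC(=C)C(I)=CO1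
F6 | step 13 | (3S)-3,4-bis(tert-butyldimethylsilyloxy)-1-[2-heptyl-5-(4,4,5,5-tetramethyl-1,3,2-dioxaborolan-2-yl)-4H-pyran-4-ylidene]-3-methylbutan-2-one | C[C@](O[Si](C)(C)C(C)(C)C)(CO[Si](C)(C)C(C)(C)C)C(=O)/C=C1/C=C(CCCCCCC)OC=C1B2OC(C)(C)C(C)(C)O2
F7 | step 13 | (3S)-3-(tert-butyldimethylsilyloxy)-1-[2-heptyl-5-(4,4,5,5-tetramethyl-1,3,2-dioxaborolan-2-yl)-4H-pyran-4-ylidene]-4-hydroxy-3-methylbutan-2-one | C[C@](O[Si](C)(C)C(C)(C)C)(CO)C(=O)/C=C1/C=C(CCCCCCC)OC=C1B2OC(C)(C)C(C)(C)O2
F8 | step 13 | (2S)-2-(tert-butyldimethylsilyloxy)-4-[2-heptyl-5-(4,4,5,5-tetramethyl-1,3,2-dioxaborolan-2-yl)-4H-pyran-4-ylidene]-2-methyl-3-oxobutanal | C[C@](O[Si](C)(C)C(C)(C)C)(C=O)C(=O)/C=C1/C=C(CCCCCCC)OC=C1B2OC(C)(C)C(C)(C)O2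
F9 | step 9 | 2-heptyl-5-iodo-3-(phenylselanyl)-2,3-dihydro-4H-pyran-4-one (racemic) | CCCCCCCC1OC=C(I)C(=O)C1[Se]c1ccccc1
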